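Subtracting neighbouring readings is the easy first step, and it needs no mechanism.

| flask | E | X | Q | temperature | remark | time |
|---|---|---|---|---|---|---|
| cedar | 0.10 M | 0.20 M | 0.20 mM | 0 °C | the very flask that is asked about, followed so far |  |
| alder | 0.067 M | 0.20 M | 0.20 mM | 0 °C | run made earlier |  |
| flask | 0.10 M | 0.200 M | 0.20 mM | 0 °C |  | 4.0 min |

| cedar: time / min | cedar: Z / % | alder: time / s | alder: Z / % |
|---|---|---|---|
| 0.500 | 30.1 | 10.0 | 41.8 |
| 1.00 | 23.3 | 25.0 | 36.4 |
| 1.50 | 21.0 | 40.0 | 29.7 |
| 2.00 | 20.2 | 60.0 | 25.7 |
| 2.50 | 20.0 | 90.0 | 23.3 |
| 3.00 | 20.2 | 120 | 22.7 |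

(standard deviation of a reading: 0.3 percentage points)

- winter: at 4.0 min add X, 50.0% of the amount charged, then wait 80 s
- summer: at 4.0 min add Q, 100% of the amount charged, then wait 80 s
- dusk: at 4.0 min raise the temperature by 15 K, then wait 80 s
- noon: change nothing and wait 80 s more
- dawn: at 4.0 min take out 90% of the Z then present, then wait 80 s

- removed Z is counted in
- additions bring no volume worth counting
- the earlier runs do not show what temperature does; that part of a forecast is a guess

- Z, in percent of the E first charged, at 4.0 min
- the option that brings most further Z ("none" if no option brings more than 2 percentage points) (winter / summer / dusk / noon / dawn / none)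
- Z present, with what was taken out counted in, in percent of the E first charged, after dusk
- Z present, with what was taken out counted in, in percent of the E first charged, after noon

In cedar, Z loses 6.8 percentage points and then 2.3 points over successive steps of 0.500 min. The rate of loss therefore shrinks by a factor f = 2.96 per step, a reading that carries the scatter. Steady shrinking makes the falls a geometric series. Its sum from the first reading is 10 points, which would end Z at 19.8%. The last 3 readings average 20.1%, so the fall stops well above zero. Z is taken here to drain reversibly into another form. By 4.0 min the fall per step has shrunk to 0.01 points, less than the scatter, so this reckoning puts Z at 20.1% then and expects nothing from noon.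

Run backwards by one step, the series gives an estimate of the pool, the Z made in all as if none had drained: 50.2%. The resting share s is Z at rest divided by that pool, and cedar's readings give s = 0.401. An even split between Z and its drained form is the zero of the scale, and cedar reads 0.0990 below it. On that picture Z ends under thermodynamic control, and a flask disturbed at the same temperature returns towards s.

Dawn removes 18 points of Z, and the drained form refills the share 1 − s of that loss, a gain at rest of 11 points. If cedar's f holds, the gap to that rest shrinks by a factor 18.1 in 80 s, so 10 points arrives in that time. Winter, supposing that a lack of X ended the making of Z and that fresh X yields as before, adds 25 points to the pool. Of that, s stays as Z, a gain of 10 points. The readings give no s for a warmer flask.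

The forecast gives 20.1% now, 20.1% after noon, 22% after dusk and dawn as best, with a dawn total near 35 against 30.1% reckoned here, and says: “The heating result is a guess.”

The flask gives 20.1% at 4.0 min, and dusk is best at 34.1%, a gain of 14 points against 11 points for winter and 10 points for dawn.

    E + Q ⇌ Q + L (K = 2.20, k = 1570 M⁻¹ s⁻¹, Ea = 40.0 kJ mol⁻¹, ΔH = −59.0 kJ mol⁻¹)
    Q + L ⇌ G (K = 8.80 M⁻¹, k = 1140 M⁻¹ s⁻¹, Ea = 39.0 kJ mol⁻¹, ΔH = −25.0 kJ mol⁻¹)
    X + G → Q + Z (k = 5440 M⁻¹ s⁻¹, Ea = 10.0 kJ mol⁻¹)
    X → J (k = 0.199 s⁻¹, Ea = 60.0 kJ mol⁻¹)
    Z + Q ⇌ D + Q, rate k5*[Q]*[Z] forward; the back reaction follows from the equilibrium constant (K = 1.50, k = 165 M⁻¹ s⁻¹, Ea = 42.0 kJ mol⁻¹, ΔH = −50.0 kJ mol⁻¹)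
    (constants at 0 °C)

At 4.00 min the flask holds Z 20.1% and D 30.2%, so its resting share Z/(Z + D) is 0.400. A neighbouring flask, the same recipe run at 15 °C, holds Z 12.0% and D 5.72% at 4.00 min. Its share is 0.677, which is 0.177 above the even split. Applied to the flask's pool of 50.3%, that share gives 34.1%.

The numbers in the tables were computed with constants of no real substance; the scatter is artificial.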